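**Retrosynthetic overview**
1. Target ⇒ its tetra-O-methyl ether; the last step cleaves four aryl methyl ethers.
2. Pyrrole (last ring made) ⇒ one anodic [2+2+1] annulation. It forms the C3–C4 bond and both C–N bonds from two molecules of 5-(2-ethoxyethenyl)-7,8-dimethoxyquinoline and 3-[(3S)-3-methylazecan-1-yl]propan-1-amine.
3. Enol ether ⇒ Suzuki coupling ⇐ C5 bromination ⇐ Skraup closure on 2,3-dimethoxyaniline (the pyridine ring of the quinoline is made first).
4. Aminopropyl-azecane ⇒ borane reduction of a ten-membered N-(2-cyanoethyl) lactam ⇐ ring-closing metathesis/hydrogenation of a diene amide (the azecane ring is made second).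
5. Diene amide ⇒ cyanoethylation ⇐ one-pot Curtius/Grignard on (S)-citronellic acid, which carries the only stereocentre.

Assumption: the target is the neutral free base as drawn. Compounds 1, 2, 7, 9, 10 and 14 are taken as catalogue chemicals, and the ee of the product equals that of purchased 9.

**Step 1**
Reactants: 1 2,3-dimethoxyaniline; 2 glycerol
Product: 5 7,8-dimethoxyquinoline, via acrolein 3 (not isolated), via 7,8-dimethoxy-1,2-dihydroquinoline 4 (not isolated)
Conditions: H2SO4 (75%), sodium 3-nitrobenzenesulfonate (0.5 equiv), FeSO4 (cat.), 135 °C, 4 h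
Reagents that add atoms: none
Why: Skraup quinoline synthesis: the aniline adds to acrolein formed from glycerol, ring closure can only occur at the single free ortho position, and the nitroarene aromatises 4; no stereocentre is involved.

**Step 2**
Reactants: 5 7,8-dimethoxyquinoline
Product: 6 5-bromo-7,8-dimethoxyquinoline
Conditions: NBS (1.05 equiv), MeCN, 0 °C to rt
Reagents that add atoms: N-bromosuccinimide, O=C1CCC(=O)N1Br
Why: Electrophilic aromatic bromination: C5 is para to the 8-methoxy group and an alpha position of the carbocycle (the same preference as C4 of 1,2-dimethoxynaphthalene), while the pyridine ring is deactivated.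

**Step 3**
Reactants: 6 5-bromo-7,8-dimethoxyquinoline; 7 (E)-2-(2-ethoxyethenyl)-4,4,5,5-tetramethyl-1,3,2-dioxaborolane
Product: 8 5-[(E)-2-ethoxyethenyl]-7,8-dimethoxyquinoline
Conditions: Pd(dppf)Cl2 (3 mol %), K2CO3 (2.5 equiv), 1,4-dioxane/H2O 5:1, 85 °C; Et3N-deactivated silica
Reagents that add atoms: none
Why: Suzuki–Miyaura coupling of an aryl bromide with an alkenyl boronate proceeds with retention of alkene geometry, and the enol ether is stable to the basic medium.

**Step 4**
Reactants: 9 (S)-citronellic acid; 10 but-3-en-1-ylmagnesium bromide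
Product: 13 N-[(2S)-2,6-dimethylhept-5-en-1-yl]pent-4-enamide, via (S)-citronelloyl azide 11 (not isolated), via isocyanate 12 (not isolated)
Conditions: DPPA (1.05 equiv), Et3N (1.1 equiv), toluene, rt then 85 °C; cool to −40 °C, 10 (0.5 M in THF, 3.0 equiv, one equivalent is consumed by the triethylammonium salt), to 0 °C; then H2O
Reagents that add atoms: diphenylphosphoryl azide, [N-]=[N+]=NP(=O)(Oc1ccccc1)Oc1ccccc1
Why: Curtius rearrangement followed by Grignard addition to the isocyanate: only the CH2 next to the purchased stereocentre migrates, so the centre is untouched and stays S because CH2N keeps the rank that CH2CO2H had.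

**Step 5**
Reactants: 13 N-[(2S)-2,6-dimethylhept-5-en-1-yl]pent-4-enamide; 14 acrylonitrile
Product: 15 N-(2-cyanoethyl)-N-[(2S)-2,6-dimethylhept-5-en-1-yl]pent-4-enamide
Conditions: 14 (3 equiv), KOtBu (0.15 equiv), tBuOH/THF 1:1, 0 °C to rt
Reagents that add atoms: none
Why: Base-catalysed cyanoethylation (aza-Michael addition): the N–H is by far the most acidic site, the amidate adds to acrylonitrile, and the adduct carbanion carries the chain by deprotonating more amide.

**Step 6**
Reactants: 15 N-(2-cyanoethyl)-N-[(2S)-2,6-dimethylhept-5-en-1-yl]pent-4-enamide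
Product: 17 3-[(9S)-9-methyl-2-oxoazecan-1-yl]propanenitrile, via unsaturated lactam 16 (not isolated)
Conditions: Hoveyda–Grubbs second-generation catalyst (5 mol %), toluene (2 mM), 80 °C, Ar sparge; concentrate to 0.05 M, then Pd/C (10 wt %), H2 (1 atm), rt
Reagents that add atoms: none
Why: Ring-closing metathesis then heterogeneous hydrogenation: the catalyst loads on the monosubstituted alkene and closes on the prenyl-type alkene with irreversible loss of isobutene, the tertiary amide populates the rotamer that brings the chain ends together, the E/Z mixture is erased by H2, and the nitrile and remote C9 are untouched.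

**Step 7**
Reactants: 17 3-[(9S)-9-methyl-2-oxoazecan-1-yl]propanenitrile
Product: 18 3-[(3S)-3-methylazecan-1-yl]propan-1-amine
Conditions: BH3·THF (6 equiv), THF, reflux; then 3 M aq HCl, reflux
Reagents that add atoms: none
Why: Borane reduction takes the tertiary lactam and the nitrile down in one operation, and this non-basic hydride avoids retro-Michael loss of the cyanoethyl group; the acid treatment frees the amine–boranes.

**Step 8**
Reactants: 8 5-[(E)-2-ethoxyethenyl]-7,8-dimethoxyquinoline (2.2 equiv); 18 3-[(3S)-3-methylazecan-1-yl]propan-1-amine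
Product: 21 tetra-O-methylhalitulin, via enamine 19 (not isolated), via 2-ethoxy-2,3-dihydropyrrole 20 (not isolated)
Conditions: CF3CO2H (1.5 equiv), MeCN/1,1,1,3,3,3-hexafluoropropan-2-ol 4:1, 40 °C, 1 h; then undivided cell, reticulated vitreous carbon anode, Pt cathode, nBu4NBF4 (0.1 M), tri(p-tolyl)amine (10 mol %), 2 mA cm−2, 2.2 F mol−1, 40 °C
Reagents that add atoms: none
Why: Proposed new method: acid-catalysed exchange of the enol ether with the primary amine gives secondary enamine 19 while the azecane nitrogen stays protonated and out of reach of the anode; the triarylaminium mediator (about +0.8 V vs SCE) oxidises only 19, the most electron-rich π system (below 8, the ammonium and the product pyrrole), to its radical cation, whose benzylic carbon is attacked by the nucleophilic aryl-bearing carbon of a second molecule of 8 to form the C3–C4 bond; the resulting α-ethoxy radical is oxidised at once to an oxocarbenium ion on which the nitrogen closes (20), loss of ethanol aromatises, and protons are reduced to H2 at the cathode; the closest known reaction types are the silver-acetate-mediated and anodic oxidative annulations of simple primary amines with free arylacetaldehydes to 1,3,4-trisubstituted pyrroles and the SOMO-type coupling of enamine radical cations with enol silanes, none shown with an enol ether acting as both aldehyde surrogate and π-nucleophile, with quinolinyl groups or with a tertiary-amine side chain; no stereocentre remains in the new ring and the azecane centre is remote.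

**Step 9**
Reactants: 21 tetra-O-methylhalitulin
Product: 22 halitulin (target)
Conditions: BBr3 (12 equiv), CH2Cl2, −78 °C to rt, Ar; then degassed H2O, pH 7 buffer; reversed-phase purification under Ar
Reagents that add atoms: none
Why: Lewis-acid aryl methyl ether cleavage: excess BBr3 saturates the four basic nitrogens and then demethylates all four ethers (the 8-OMe is assisted by the peri nitrogen), 3,4-diarylpyrroles tolerate the reagent, and the saturated stereocentre cannot epimerise.

**Compound list**
1 | 2,3-dimethoxyaniline | COc1cccc(N)c1OC | starting material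
2 | glycerol | OCC(O)CO | starting material
3 | acrolein | C=CC=O | intermediate
4 | 7,8-dimethoxy-1,2-dihydroquinoline | COc1ccc2C=CCNc2c1OC | intermediate
5 | 7,8-dimethoxyquinoline | COc1ccc2cccnc2c1OC | intermediate
6 | 5-bromo-7,8-dimethoxyquinoline | COc1cc(Br)c2cccnc2c1OC | intermediate
7 | (E)-2-(2-ethoxyethenyl)-4,4,5,5-tetramethyl-1,3,2-dioxaborolane | CCO/C=C/B1OC(C)(C)C(C)(C)O1 | starting material
8 | 5-[(E)-2-ethoxyethenyl]-7,8-dimethoxyquinoline | CCO/C=C/c1cc(OC)c(OC)c2ncccc12 | intermediate
9 | (S)-citronellic acid, (3S)-3,7-dimethyloct-6-enoic acid | CC(C)=CCC[C@H](C)CC(=O)O | starting material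
10 | but-3-en-1-ylmagnesium bromide | C=CCC[Mg]Br | starting material
11 | (3S)-3,7-dimethyloct-6-enoyl azide | CC(C)=CCC[C@H](C)CC(=O)N=[N+]=[N-] | intermediate
12 | (6S)-7-isocyanato-2,6-dimethylhept-2-ene | CC(C)=CCC[C@H](C)CN=C=O | intermediate
13 | N-[(2S)-2,6-dimethylhept-5-en-1-yl]pent-4-enamide | CC(C)=CCC[C@H](C)CNC(=O)CCC=C | intermediate
14 | acrylonitrile | C=CC#N | starting material
15 | N-(2-cyanoethyl)-N-[(2S)-2,6-dimethylhept-5-en-1-yl]pent-4-enamide | CC(C)=CCC[C@H](C)CN(CCC#N)C(=O)CCC=C | intermediate
16 | 3-[(9S)-9-methyl-2-oxo-3,4,7,8,9,10-hexahydroazecin-1(2H)-yl]propanenitrile (E/Z mixture at C5=C6) | C[C@H]1CCC=CCCC(=O)N(CCC#N)C1 | intermediate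
17 | 3-[(9S)-9-methyl-2-oxoazecan-1-yl]propanenitrile | C[C@H]1CCCCCCC(=O)N(CCC#N)C1 | intermediate
18 | 3-[(3S)-3-methylazecan-1-yl]propan-1-amine | C[C@H]1CCCCCCCN(CCCN)C1 | intermediate
19 | N-[(E)-2-(7,8-dimethoxyquinolin-5-yl)ethenyl]-3-[(3S)-3-methylazecan-1-yl]propan-1-amine | C[C@H]1CCCCCCCN(CCCN/C=C/c2cc(OC)c(OC)c3ncccc23)C1 | intermediate
20 | 2-ethoxy-3,4-bis(7,8-dimethoxyquinolin-5-yl)-1-{3-[(3S)-3-methylazecan-1-yl]propyl}-2,3-dihydro-1H-pyrrole (diastereomer mixture at C2/C3 of the pyrroline) | C[C@H]1CCCCCCCN(CCCN2C=C(c3cc(OC)c(OC)c4ncccc34)C(c3cc(OC)c(OC)c4ncccc34)C2OCC)C1 | intermediate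
21 | tetra-O-methylhalitulin, 3,4-bis(7,8-dimethoxyquinolin-5-yl)-1-{3-[(3S)-3-methylazecan-1-yl]propyl}-1H-pyrrole | C[C@H]1CCCCCCCN(CCCn2cc(-c3cc(OC)c(OC)c4ncccc34)c(-c3cc(OC)c(OC)c4ncccc34)c2)C1 | intermediate
22 | halitulin, 5,5'-(1-{3-[(3S)-3-methylazecan-1-yl]propyl}-1H-pyrrole-3,4-diyl)bis(quinoline-7,8-diol) | C[C@H]1CCCCCCCN(CCCn2cc(-c3cc(O)c(O)c4ncccc34)c(-c3cc(O)c(O)c4ncccc34)c2)C1 | target

**Total step count:** 9. **Longest linear sequence:** 6 (steps 4–9, from 9). The quinoline arm is 5 steps (1–3, 8, 9).

**Three steps most likely to fail**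

*Step 8 (proposed new step).*
- The enol ether/amine exchange may be slow.
- The two peri-hindered benzylic carbons may couple poorly.
- The α-free pyrrole may be over-oxidised or foul the anode.

The fallback uses known chemistry, sets out from 8 and 18, and drops both the electrode and the masked aldehyde. Compound 8 is hydrolysed (1 M HCl, THF, rt) to 2-(7,8-dimethoxyquinolin-5-yl)acetaldehyde F1. F1 (2.2 equiv) is then combined with 18 in the established stoichiometric silver-acetate oxidative annulation of primary amines with arylacetaldehydes (AgOAc 2.5 equiv, NaOAc, THF, 60 °C). This comes back to the route at 21.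

*Step 6.* Ten-membered ring closure by metathesis may stall at open-chain or cyclic dimers. The fallback sets out from 15 and closes the same C5=C6 bond by reductive carbonyl coupling. Ozonolysis (O3, CH2Cl2, −78 °C; Me2S) gives N-(2-cyanoethyl)-N-[(2S)-2-methyl-5-oxopentyl]-4-oxobutanamide F2. An intramolecular McMurry coupling with low-valent titanium (TiCl3(DME)1.5, Zn(Cu), DME, reflux, syringe-pump addition over 30 h) then comes back to the route at 16. Compound 16 is hydrogenated to 17 as in step 6.

*Step 5.* An acyclic secondary amide is a sluggish Michael donor, and acrylonitrile may polymerise first. The fallback sets out from 9 and builds the nitrogen substituents in the opposite order.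
- The same Curtius sequence (through 11 and 12) is finished with aq NaOH/THF to give (2S)-2,6-dimethylhept-5-en-1-amine F3.
- The free amine adds cleanly to 14 (MeOH, rt) to give 3-{[(2S)-2,6-dimethylhept-5-en-1-yl]amino}propanenitrile F4.
- Acylation with pent-4-enoyl chloride (Et3N, CH2Cl2, 0 °C) comes back to the route at 15.

**Further compounds**
F1 | step 8 | 2-(7,8-dimethoxyquinolin-5-yl)acetaldehyde | O=CCc1cc(OC)c(OC)c2ncccc12
F2 | step 6 | N-(2-cyanoethyl)-N-[(2S)-2-methyl-5-oxopentyl]-4-oxobutanamide | O=CCC[C@H](C)CN(CCC#N)C(=O)CCC=O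
F3 | step 5 | (2S)-2,6-dimethylhept-5-en-1-amine | CC(C)=CCC[C@H](C)CN
F4 | step 5 | 3-{[(2S)-2,6-dimethylhept-5-en-1-yl]amino}propanenitrile | CC(C)=CCC[C@H](C)CNCCC#N
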